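## Retrosynthetic overview

1. Target 12 ⇐ bicyclic lactone 8: one-pot hydrogenolysis of the push–pull cyclopropane bond, the aryl ketone (to CH2) and the benzyl ether; C3 ends trans by equilibration at the β-keto lactone stage.
2. 8 ⇐ diazo β-keto ester 7: catalytic asymmetric intramolecular cyclopropanation closes the γ-lactone and the cyclopropane in the same operation and sets the carbon that becomes C4.
3. 7 ⇐ β-keto ester 6 (diazo transfer) ⇐ allylic alcohol 2 + benzoic acid 3, joined through an acyl Meldrum's acid / aroylketene.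
4. 2 ⇐ methyl 3,4,5-trimethoxycinnamate 1 (ester reduction).
5. Ring order: both arenes are bought; the lactone and cyclopropane rings form together in step 4; the cyclopropane is opened in step 5, leaving the lactone.

Assumption: the enantiomer of the chiral cobalt porphyrin used in step 4 is taken to be the one that gives (1S,5R,6S)-8; the sense of induction for this substrate is checked on the first run (chiral HPLC, rotation of 12) and the mirror-image ligand is used if it is the reverse.

## Route

Step 1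
Reactants: 1 methyl (E)-3-(3,4,5-trimethoxyphenyl)prop-2-enoate
Product: 2 (E)-3-(3,4,5-trimethoxyphenyl)prop-2-en-1-ol
Conditions: i-Bu2AlH (2.3 equiv), CH2Cl2, −78 to 0 °C
Reagents that add atoms: none
Why: Hydride reduction of an α,β-unsaturated ester with i-Bu2AlH is a clean 1,2-reduction to the allylic alcohol that leaves the E alkene and the aryl methyl ethers untouched, and no stereocentre is formed.

Step 2
Reactants: 3 4-(benzyloxy)-3-methoxybenzoic acid; 2 (E)-3-(3,4,5-trimethoxyphenyl)prop-2-en-1-ol
Product: 6 (E)-3-(3,4,5-trimethoxyphenyl)prop-2-en-1-yl 3-[4-(benzyloxy)-3-methoxyphenyl]-3-oxopropanoate, via acyl Meldrum's acid 4 (not isolated), via aroylketene 5 (not isolated)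
Conditions: Meldrum's acid, DCC, DMAP, CH2Cl2, 0 °C to rt; filter, aq. KHSO4 wash, evaporate; then 2, toluene, 110 °C
Reagents that add atoms: Meldrum's acid (2,2-dimethyl-1,3-dioxane-4,6-dione), CC1(C)OC(=O)CC(=O)O1
Why: Carbodiimide-mediated C-acylation of Meldrum's acid followed by thermal cycloreversion (loss of acetone and CO2) gives the aroylketene, which the primary allylic alcohol traps as the β-keto ester (Oikawa–Yonemitsu β-keto ester synthesis), and no stereocentre is formed.

Step 3
Reactants: 6 (E)-3-(3,4,5-trimethoxyphenyl)prop-2-en-1-yl 3-[4-(benzyloxy)-3-methoxyphenyl]-3-oxopropanoate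
Product: 7 (E)-3-(3,4,5-trimethoxyphenyl)prop-2-en-1-yl 3-[4-(benzyloxy)-3-methoxyphenyl]-2-diazo-3-oxopropanoate
Conditions: 4-acetamidobenzenesulfonyl azide, Et3N, MeCN, 0 °C to rt
Reagents that add atoms: 4-acetamidobenzenesulfonyl azide, CC(=O)Nc1ccc(cc1)S(=O)(=O)N=[N+]=[N-]
Why: Regitz diazo transfer to the doubly activated methylene of a β-keto ester proceeds under mild amine base without touching the allylic ester or the alkene, and no stereocentre is formed.

Step 4
Reactants: 7 (E)-3-(3,4,5-trimethoxyphenyl)prop-2-en-1-yl 3-[4-(benzyloxy)-3-methoxyphenyl]-2-diazo-3-oxopropanoate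
Product: 8 (1S,5R,6S)-1-[4-(benzyloxy)-3-methoxybenzoyl]-6-(3,4,5-trimethoxyphenyl)-3-oxabicyclo[3.1.0]hexan-2-one
Conditions: [Co(3,5-DitBu-ChenPhyrin)] (2 mol %), toluene, 40 °C
Reagents that add atoms: none
Why: This is an asymmetric intramolecular carbene cyclopropanation of an acceptor/acceptor allyl diazoacetate under metalloradical catalysis by the divalent cobalt porphyrin, in which the cobalt-bound carbene radical adds 5-exo to the styrenyl alkene inside the chiral, hydrogen-bonding cavity (closing the lactone and fixing C5) and the resulting benzylic radical then closes the cyclopropane, so that C1 follows from the cis ring fusion and the E alkene places the aryl group exo at C6.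

Step 5
Reactants: 8 (1S,5R,6S)-1-[4-(benzyloxy)-3-methoxybenzoyl]-6-(3,4,5-trimethoxyphenyl)-3-oxabicyclo[3.1.0]hexan-2-one
Product: 12 (3R,4R)-3-(4-hydroxy-3-methoxybenzyl)-4-(3,4,5-trimethoxybenzyl)dihydrofuran-2(3H)-one, via O-benzyl keto lactone 9 (not isolated), via phenolic keto lactone 10 (not isolated), via benzylic alcohol 11 (not isolated)
Conditions: H2 (4 atm), 10% Pd/C, AcOH, HClO4 (cat.), 50 °C
Reagents that add atoms: none
Why: Three catalytic hydrogenolyses run in one pot, namely cleavage of the donor–acceptor C1–C6 cyclopropane bond (C5 is untouched and becomes C4 of the lactone), O-debenzylation, and reduction of the para-hydroxyaryl ketone through the benzylic alcohol to CH2, while C3 is set under thermodynamic control at the readily enolised β-keto lactone stage (aroyl trans to the C4 benzyl group) and is not touched afterwards, which gives the (3R,4R) trans lactone.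

## Compound list

1 | methyl (E)-3-(3,4,5-trimethoxyphenyl)prop-2-enoate | COC(=O)/C=C/c1cc(OC)c(OC)c(OC)c1 | starting material
2 | (E)-3-(3,4,5-trimethoxyphenyl)prop-2-en-1-ol | OC/C=C/c1cc(OC)c(OC)c(OC)c1 | intermediate
3 | 4-(benzyloxy)-3-methoxybenzoic acid | COc1cc(C(=O)O)ccc1OCc1ccccc1 | starting material
4 | 5-[4-(benzyloxy)-3-methoxybenzoyl]-2,2-dimethyl-1,3-dioxane-4,6-dione (acyl Meldrum's acid) | COc1cc(C(=O)C2C(=O)OC(C)(C)OC2=O)ccc1OCc1ccccc1 | intermediate
5 | 3-[4-(benzyloxy)-3-methoxyphenyl]prop-1-ene-1,3-dione (aroylketene) | COc1cc(C(=O)C=C=O)ccc1OCc1ccccc1 | intermediate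
6 | (E)-3-(3,4,5-trimethoxyphenyl)prop-2-en-1-yl 3-[4-(benzyloxy)-3-methoxyphenyl]-3-oxopropanoate | COc1cc(/C=C/COC(=O)CC(=O)c2ccc(OCc3ccccc3)c(OC)c2)cc(OC)c1OC | intermediate
7 | (E)-3-(3,4,5-trimethoxyphenyl)prop-2-en-1-yl 3-[4-(benzyloxy)-3-methoxyphenyl]-2-diazo-3-oxopropanoate | COc1cc(/C=C/COC(=O)C(=[N+]=[N-])C(=O)c2ccc(OCc3ccccc3)c(OC)c2)cc(OC)c1OC | intermediate
8 | (1S,5R,6S)-1-[4-(benzyloxy)-3-methoxybenzoyl]-6-(3,4,5-trimethoxyphenyl)-3-oxabicyclo[3.1.0]hexan-2-one | O=C1OC[C@@H]2[C@@H](c3cc(OC)c(OC)c(OC)c3)[C@]12C(=O)c1ccc(OCc2ccccc2)c(OC)c1 | intermediate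
9 | (3S,4R)-3-[4-(benzyloxy)-3-methoxybenzoyl]-4-(3,4,5-trimethoxybenzyl)dihydrofuran-2(3H)-one | COc1cc(C(=O)[C@H]2C(=O)OC[C@@H]2Cc2cc(OC)c(OC)c(OC)c2)ccc1OCc1ccccc1 | intermediate
10 | (3S,4R)-3-(4-hydroxy-3-methoxybenzoyl)-4-(3,4,5-trimethoxybenzyl)dihydrofuran-2(3H)-one | COc1cc(C(=O)[C@H]2C(=O)OC[C@@H]2Cc2cc(OC)c(OC)c(OC)c2)ccc1O | intermediate
11 | (3S,4R)-3-[hydroxy(4-hydroxy-3-methoxyphenyl)methyl]-4-(3,4,5-trimethoxybenzyl)dihydrofuran-2(3H)-one (both carbinol epimers) | COc1cc(C(O)[C@H]2C(=O)OC[C@@H]2Cc2cc(OC)c(OC)c(OC)c2)ccc1O | intermediate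
12 | (3R,4R)-3-(4-hydroxy-3-methoxybenzyl)-4-(3,4,5-trimethoxybenzyl)dihydrofuran-2(3H)-one | COc1cc(C[C@H]2C(=O)OC[C@@H]2Cc2cc(OC)c(OC)c(OC)c2)ccc1O | target

## Step count and risks

Total steps: 5. Longest linear sequence: 5 (1 → 2 → 6 → 7 → 8 → 12); acid 3 enters at step 2.

**Step 4 (most likely to fail).** The enantioselectivity with an aroyl acceptor and the sense of induction are not secured. A dihydrofuran isomer from O-closure would be harmless, since benzylic C–O hydrogenolysis in step 5 also leads to 9. The fallback sets out from 3 and comes back at 9, taking the stereocentre from the chiral pool. (R)-Epichlorohydrin and dimethyl malonate (NaOMe, MeOH, reflux) give methyl (1S,5R)-2-oxo-3-oxabicyclo[3.1.0]hexane-1-carboxylate F1, again closing cyclopropane and lactone together, with inversion at the epoxide carbon. Commercial 3,4,5-trimethoxyphenylmagnesium bromide with catalytic CuI (THF, −30 °C) opens the cyclopropane at its CH2 to methyl (4R)-2-oxo-4-(3,4,5-trimethoxybenzyl)tetrahydrofuran-3-carboxylate F2. LiCl in wet DMSO at 140 °C removes the ester to give (4R)-4-(3,4,5-trimethoxybenzyl)dihydrofuran-2(3H)-one F3. Acid 3 is converted with (COCl)2 and catalytic DMF into 4-(benzyloxy)-3-methoxybenzoyl chloride F4. The lithium enolate of F3 (LiN(SiMe3)2, 2.2 equiv, THF, −78 °C) is C-acylated with F4 to give 9, which is submitted to the conditions of step 5.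

**Step 5.** The ketone deoxygenation may stall at 10 or 11, and dehydration of 11 followed by alkene hydrogenation could give some cis lactone. The fallback sets out from 8 and comes back at 12. Neutral hydrogenolysis (H2 1 atm, 10% Pd/C, EtOAc, rt) is stopped after cyclopropane and benzyl ether cleavage and 10 is isolated. The ketone is then removed by ionic hydrogenation (Et3SiH, CF3CO2H, 0 °C to rt), and any cis isomer is equilibrated to the more stable trans lactone with DBU in toluene at 80 °C. No compound outside the list is made (F0).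

**Step 2.** C-acylation of Meldrum's acid by the electron-rich benzoic acid can be sluggish and the ketene may be trapped inefficiently. The fallback sets out from 2 and comes back at 6. Crossed Claisen condensation of commercial 1-[4-(benzyloxy)-3-methoxyphenyl]ethanone with dimethyl carbonate (NaH, THF, reflux) gives methyl 3-[4-(benzyloxy)-3-methoxyphenyl]-3-oxopropanoate F5. Heating F5 with 2 in toluene (DMAP cat., methanol distilled off) transesterifies it to 6.

## Further compounds

F1 | step 4 | methyl (1S,5R)-2-oxo-3-oxabicyclo[3.1.0]hexane-1-carboxylate | O=C1OC[C@@H]2C[C@]12C(=O)OC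
F2 | step 4 | methyl (4R)-2-oxo-4-(3,4,5-trimethoxybenzyl)tetrahydrofuran-3-carboxylate (C3 epimers) | COC(=O)C1C(=O)OC[C@@H]1Cc1cc(OC)c(OC)c(OC)c1
F3 | step 4 | (4R)-4-(3,4,5-trimethoxybenzyl)dihydrofuran-2(3H)-one | O=C1OC[C@@H](C1)Cc1cc(OC)c(OC)c(OC)c1
F4 | step 4 | 4-(benzyloxy)-3-methoxybenzoyl chloride | COc1cc(C(=O)Cl)ccc1OCc1ccccc1
F0 | step 5 | none | none
F5 | step 2 | methyl 3-[4-(benzyloxy)-3-methoxyphenyl]-3-oxopropanoate | COC(=O)CC(=O)c1ccc(OCc2ccccc2)c(OC)c1
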